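Divide the product a run has made by the catalyst charged: that ratio is what you need for this flask. The flask is the noon run, followed further; the summer run had twice the free catalyst.

in all of them: substrate 0.50 M
- noon: partner 2.5 M; protic impurity 10 mM; free catalyst 14 mM; the very flask that is asked about, followed so far
- summer: partner 2.5 M; protic impurity 10 mM; free catalyst 28 mM; run made earlier
- flask: partner 2.50 M; protic impurity 10.0 mM; free catalyst 14 mM; time 25 h

noon run (percent of the substrate charged)

| time / h | product / % | substrate / % |
|---|---|---|
| 3.00 | 86 | 16 |
| 6.00 | 84 | 16 |
| 10.0 | 85 | 14 |
| 12.0 | 84 | 17 |
| 15.0 | 85 | 18 |

summer run (percent of the substrate charged)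

| time / min | product / % | substrate / % |
|---|---|---|
| 10.0 | 37 | 65 |
| 30.0 | 83 | 20 |
| 60.0 | 99 | 1 |
| 80.0 | 102 | 0 |
| 120 | 99 | 0 |

(scatter of a reading: 1.5 percentage points)

- birch: at 25 h add free catalyst, 100% of the amount charged, then wait 12 h
- oak: at 25 h take out 90% of the product then present, then wait 12 h
- ash: change nothing and wait 12 h more

- product, in percent of the substrate first charged, at 25 h
- which option adds most product ("none" when 2 percentage points or less is all one gets) (birch / oak / ash / none)
- product present, with what was taken out counted in, in percent of the substrate first charged, after birch
- product present, with what was taken out counted in, in percent of the substrate first charged, after oak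

- what is taken out of product is counted as made
- the earlier runs were read with a standard deviation of 1.5 percentage points
- additions bring no volume worth counting

1. In the noon run, product stands flat from 86% at 3.00 h to 85% at 15.0 h, with substrate still present. In the summer run, it reads 99% at 60.0 min. An equilibrium plateau should not move with the amount of catalyst, so I read the noon stop as catalyst that quits.

2. Suppose each catalyst makes a fixed number of turns before it is lost. The noon plateau reads 30.3 turns: this is the turnover budget (the turnover number), the concentration of product made per concentration of catalyst charged.

3. Multiply back. The summer charge carries a budget of 0.848 M, more than its 0.50 M of substrate, so that run should use up its substrate, and substrate reads 0% at 120 min. The noon charge carries 0.424 M, less than its substrate.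

4. At 25 h I therefore expect 84.8%. Waiting and taking product out bring no new budget, so ash and oak stay there. Birch brings 0.424 M, more than the 0.0760 M of substrate remaining, so I expect it to reach the whole charge, 100%.

The forecast says 85% now, 99% after birch against my 100%, 85% after oak and birch as best, and of oak it gives as its ground that “removing product does nothing without live catalyst”.

The flask gives 84.6% at 25 h, 99.9% after birch and 84.6% after oak. Birch adds 15 percentage points, while oak and ash add 0 points, so the best option is birch.

    substrate + partner + free catalyst → product + free catalyst, rate k1*[substrate]*[partner]*[free catalyst]/(1 + ([substrate]/sat1)) (16.0 mM, k = 0.330 L² mol⁻² s⁻¹)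
    partner + protic impurity → quenched reagent (k = 0.0190 L mol⁻¹ s⁻¹)
    free catalyst → spent catalyst (k = 3.70 × 10⁻⁴ s⁻¹)
    2 substrate → homo dimer (k = 2.60 × 10⁻⁷ L mol⁻¹ s⁻¹)

Now take the neighbour charged with 1.0 M of partner. The making step is first order in partner, the loss of free catalyst has no partner in it, and the neighbour's substrate stays far above 16 mM, so scale the budget by the partner charge: 12.1 turns, or 33.9% of the substrate. That neighbour gives 34.6%, with free catalyst at 0% of its charge and 64.4% of its substrate still there at 25.0 h.

The earlier runs and the new flask are calculated for an exercise; noise was put on by code.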